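I started with an easy step. I assumed that little of gamma's reagent had gone by 48.0 h, though no reading measured it. The feed also made each volume twice the start. The reagent charge could therefore stand for c_reagent when comparing runs.

| flask | substrate | reagent | free catalyst | second catalyst | remark | time |
|---|---|---|---|---|---|---|
| gamma | 0.40 M (fed, over 20 h) | 0.84 M | 0.80 mM | 1.2 mM | run made earlier; the fed solution adds 1.0 times the starting volume |  |
| delta | 0.40 M (fed, over 20 h) | 1.3 M | 0.80 mM | 1.2 mM | run made earlier; the fed solution adds 1.0 times the starting volume |  |
| flask | 0.40 M (fed, over 20 h) | 0.600 M | 0.80 mM | 1.2 mM | the fed solution adds 1.0 times the starting volume | 50 h |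

- gamma (time / h: target / %, open intermediate / %): 12.0: 0.2, 16.1; 25.0: 1.2, 41.6; 40.0: 2.4, 52.4; 48.0: 2.8, 54.2
- delta (time / h: target / %, open intermediate / %): 6.00: 0.2, 5.0; 20.0: 0.9, 33.0; 30.0: 3.1, 45.7; 48.0: 4.9, 50.7

(standard deviation of a reading: 0.5 percentage points)

- in percentages every species weighs as the substrate in it: one idle adduct counts as two
- for target the idle adduct is counted in
- charges are per starting volume, the dose included; the dosed solution carries all of it
- steps that have been proposed: substrate + free catalyst <-> free catalyst + open intermediate; second catalyst + open intermediate <-> catalyst intermediate; reagent + catalyst intermediate -> second catalyst + target; target -> over-reaction product; substrate + target <-> idle adduct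
- in an amount of target, one idle adduct counts as one target
- percentages count the whole charge, also what has not yet gone in

1. how much target the flask holds at 50 h, in percent of the substrate charged
2. how much open intermediate the flask holds at 50 h, in percent of the substrate charged
3. how much over-reaction product the flask holds at 50 h, in percent of the substrate charged
4. how much substrate the flask holds at 50 h, in percent of the substrate charged
5. concentration of reagent at 50 h, in M

In the proposed steps, reagent and catalyst intermediate give target, and open intermediate feeds catalyst intermediate. Taking reagent as nearly constant, I treated that step as pseudo-first-order in catalyst intermediate. I assumed the making of target follows c_reagent times open intermediate, while target leaks away in a first-order step. A level held between making and leak then gives a ratio to read from the last readings: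

gamma: 2.8% / (0.84 M × 54.2%) = 0.0615 M⁻¹

delta: 4.9% / (1.3 M × 50.7%) = 0.0743 M⁻¹

These are readings, with 0.5 percentage points on each. Their mean, 0.0679 M⁻¹, is my hold ratio: target per unit of c_reagent and per unit of open intermediate.

For the flask I borrowed gamma's 54.2% of open intermediate. That gave a bracket for target:

lower bound, gamma's ratio: 2.00%

upper bound, delta's ratio: 2.42%

The forecast gave target 2.1%, open intermediate 56%, over-reaction product 6.3%, substrate 35% and c_reagent 0.283 M. Its ground for target was “Its level scales about with reagent”. Its target lay inside my bracket .

The flask gave target 2.32%, open intermediate 55.2%, over-reaction product 3.03%, substrate 39.3% and c_reagent 0.289 M. The forecast stood within tolerance on each.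

    substrate + free catalyst ⇌ free catalyst + open intermediate (K = 1.60, k = 0.0350 M⁻¹ s⁻¹)
    second catalyst + open intermediate ⇌ catalyst intermediate (K = 0.690 M⁻¹, k = 0.0580 M⁻¹ s⁻¹)
    reagent + catalyst intermediate → second catalyst + target (k = 0.00710 M⁻¹ s⁻¹)
    target → over-reaction product (k = 1.60 × 10⁻⁵ s⁻¹)
    substrate + target ⇌ idle adduct, settled at all times (K = 0.790 M⁻¹)

At 50 h the flask held far more open intermediate than target. With that open intermediate, the hold ratio gave 2.25% target. The neighbour flask with 2.0 × 10⁻⁴ M free catalyst held 33.0% open intermediate, so the ratio gave 1.34%, and it held 1.26%. The largest single effect on the flask's target was the backward run from catalyst intermediate to second catalyst + open intermediate: without that run it held 18.5% target, against 2.32%, which made up 17% of what was missing.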